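The numbers were drawn at random within sensible limits; what happens was integrated by code.

Whatever the temperature, each part of the charged starting material stood at every moment as starting material, intermediate, target or over-reaction product, so the intermediate in a flask was what had been converted minus what had gone on to the two later forms.

| setting | autumn | dawn | summer | spring |
|---|---|---|---|---|
| starting material | 0.077 M | 0.077 M | 0.077 M | 0.077 M |
| solid partner | 0.193 M | 0.193 M | 0.193 M | 0.193 M |
| temperature | 65 °C | 40 °C | 15 °C | −10 °C |
| time | 1.5 h | 1.5 h | 1.5 h | 1.5 h |

- the flask with the highest amount of intermediate, in percent of the starting material charged ("all alike" if they lie within 1.5 percentage points) (autumn / dawn / summer / spring / all alike)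
- final intermediate, as a percentage of the starting material charged, in autumn
- final intermediate, as a percentage of the starting material charged, in dawn
- final intermediate, as a percentage of the starting material charged, in summer
- final intermediate, as a percentage of the starting material charged, in spring

- a doubled species enters its step squared and goes two at a time
- as a solid, counted per litre of solution: solid partner
- all constants are for 40 °C and move with temperature by the activation energies and enthalpies
- at the start none of the solid partner is in solution

    fresh partner + intermediate ⇌ target (K1 = 36 /M, k1 = 9.7 /M/h, Ea1 = 78.0 kJ/mol, ΔH1 = 8.00 kJ/mol)
    2 fresh partner → homo product (k2 = 10 /M/h, Ea2 = 54.0 kJ/mol)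
    starting material → intermediate (k3 = 2.2 /h, Ea3 = 92.0 kJ/mol)
    fresh partner + target → over-reaction product (k4 = 1.3 /M/h, Ea4 = 59.0 kJ/mol)
    solid partner ⇌ fresh partner, rate k5*(cs5 - [fresh partner]) while solid is left; crystals form when [fresh partner] > cs5 (cs5 = 46 mM, k5 = 0.63 /h)
    (constants at 40 °C)

Conversion here runs through one first-order step, starting material → intermediate (k3 = 2.2 /h, Ea3 = 92.0 kJ/mol), so I counted lifetimes. Let k be the rate constant of that step at the flask's temperature and t the time of the run, 1.5 h. The mean lifetime of the starting material is then the inverse of k, and the share of it left is e^(−N), where N = k·t. In dawn, whose temperature is the one the constants are given at, k is 2.2 /h, which makes 3.30 the count N of mean lifetimes of the starting material in the run.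

I set up a small table with one row per flask and two columns, N and the share left, moving k with the activation energy 92.0 kJ/mol. Autumn's row read 45.0, more lifetimes than dawn's, with a share left of <0.001 %. Dawn's row read 3.30 with 3.69 % left, so its converted share, the ceiling on its intermediate by the balance above, was 96.3 %. Summer's row read 0.154 and spring's 0.00401, which are less than one lifetime each, and I took their converted shares, 14.3 % and 0.400 %, as my answers for those two flasks. Reading the rows down, the summer and spring figures stood below dawn's ceiling, but autumn's ceiling stood above dawn's. My count held nothing about the target, so I stopped there and left dawn against autumn open.

The forecast named dawn, with 71 % in autumn, 84.4 % in dawn, 14.1 % in summer and 0.4 % in spring, on the ground that “Step 3 sets the supply of intermediate”. Its summer figure stood below mine.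

The simulation gave dawn as the highest, with 73.0 % in autumn, 84.6 % in dawn, 14.1 % in summer and 0.400 % in spring, so the forecast held within the tolerance.

In dawn the count of 3.30 lifetimes gave 3.69 % left, and the flask held 3.7 % of its starting material. Taking away what the temperature does to the making of intermediate, the largest single effect of temperature, moved the gap in final intermediate between autumn and spring from 73 percentage points to −0.13 points. The neighbour flask, read at dawn's temperature after 4.0 h, had 8.80 lifetimes, which gave 0.0151 % left, and it held 0.015 %, with target at 31.2 % and intermediate down to 67.2 %.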